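## Structural features

The target is a flavone: a benzene ring A is fused through C4a–C8a to a 4-pyranone ring C, which carries the 2,3,4-trimethoxyphenyl ring B at C2 through the C2–C1' bond. It has no stereocentre, so nothing stereochemical has to be set or preserved. Ring A is oxygenated at C5, C7, C8 and C8a and has C6 as its only CH; ring B carries three contiguous methoxy groups. The fragile elements are the vinylogous ester of ring C (opened at C2 by hydroxide and other hard nucleophiles), the C5 methoxy group peri to the C4 carbonyl (cleaved by Lewis acids), and the two electron-rich arenes (easily oxidised). The real difficulty is regiochemical and lies in ring A: the C8a oxygen must differ from the three methoxy oxygens on a ring with one free position, so late functionalisation of a simpler arene would have to tell very similar sites apart. The key step uses the fact that the C8a oxygen is para to C6–H, adjacent to the methoxy carbons C8 and C7, and adjacent to C4a, which bears the carbonyl carbon C4. A 2,3-dimethoxycyclobutenone maps onto this: its carbonyl carbon becomes C8a, its alkene carbons become C8 and C7, and its C4–H becomes C6–H. A methoxyacrylate unit supplies C5 with its methoxy group and C4a with the C4 ester.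

## Logic of the disconnections

Ring C of 19 is opened at the O1–C2 bond. This enol ether bond is the retron of a conjugate addition of the C8a oxygen to an alkynone, so the cut leads through 18 to 17, in which rings A and B are linked only by a three-carbon ynone. One ring is removed and no redox adjustment is created. The forward step must close 6-endo at C2 and not 5-exo at C3. This is secured by letting a secondary amine occupy C2 first, so that 18 is the species that cyclises.

17 is cut at the C3–C4 bond between the carbonyl carbon and the alkyne. This is the most convergent cut available: it separates the acyl electrophile 16 (from 13), which holds all of ring A, from 15, which holds all of ring B. The forward acylation must run at room temperature so that the hindered aroyl–palladium species does not lose CO. The C8a oxygen must be masked as its acetate so that 16 cannot acylate itself.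

15 is traced to 14 by removing the terminal alkyne carbon; the C≡C bond is made from the C=O bond by a one-carbon homologation. The gain is a cheap starting material that already has the three ring B methoxy groups in place. The forward step only asks for a non-enolisable aldehyde, which 14 is.

13 is related to 11 through 12 by O-acetylation and ester hydrolysis; no skeletal bond is cut. These changes are placed here so that the key step can deliver the acyl carbon as an ester and the C8a oxygen as a free phenol. The forward demand is that a di-ortho-substituted ester is hydrolysed and that 12 is handled without loss of CO2.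

11 is cut at C5–C6 and at C4a–C8a. The two cuts dismantle ring A completely into the four-carbon ring of 3 (C6, C7, C8, C8a) and the acrylate unit of 7 (C5, C4a, C4), with 8, 9 and 10 as the intermediates between them. The reason is that the positions of all four ring A oxygens are then fixed by connectivity and not by the directing effects of an arene. The gain is that a pentasubstituted, tetra-oxygenated benzene is exchanged for two small building blocks. The forward step demands a palladium-catalysed coupling at the sp3 carbon of 3 with a hindered α-alkoxyalkenyl stannane, then a ring opening and ring closure near 100 °C that tolerate an ester.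

3 is taken back to 2 by exchanging C–Cl for C–OH, and 2 to 1 by exchanging the carbinol for a carbonyl group. 1 is symmetric, so either carbonyl gives the same product, and it already contains the C7 and C8 methoxy groups. The forward steps must avoid protic acid, which would ionise the C4–O or C4–Cl bond with allylic transposition and loss of a methyl group.

7 is cut at the C–Sn bond to 5 and the vinyllithium 6, which comes from 4 by removal of the C3 hydrogen cis to the ester. The gain is that the acrylate unit with its methoxy group is bought and not built. The forward step must be cold enough that 6 does not attack the ester of a second molecule, and it must keep the alkene geometry, which chelation of lithium by the ester should ensure.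

## Other disconnections considered

Alternative 1: This plan cuts C2–C3 and C3–C4 of ring C and removes C3 as a one-carbon unit. It leads back to the silyl enol ether A2 of the 2-arylbenzofuran-3(2H)-one A3.
- Forward key step: dichlorocarbene (CHCl3, KO-t-Bu) would cyclopropanate the C2=C3 bond of A2, and the dichlorocyclopropane would open with loss of chloride and of the silyl group to the 3-chloroflavone A1. A hydrodechlorination would then be needed to reach 19.
- In its favour: the ring expansion can only give a six-membered ring C, so no flavone/aurone ambiguity exists. The reagents are cheap and neither tin nor palladium is needed.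
- Against it here: A3 must already carry the 4,6,7-trimethoxy pattern, so the ring A problem is moved to an earlier arene and not solved. KO-t-Bu can desilylate A2, after which the free enolate of A3 would meet the carbene less selectively. The two electron-rich arenes are carbene acceptors themselves. A chlorine is put on C3 only to be removed again next to a reducible C2=C3 bond.
- Comparison: structurally it works on ring C, where the target is easy, while the chosen plan works on ring A, where it is hard. Mechanistically it replaces a palladium coupling and two electrocyclic steps by a carbene addition and a cyclopropyl-to-allyl opening of comparable precedent. In step count from A3 (silylation, expansion, dechlorination) it equals the three steps (7, 8, 9) that the chosen plan spends on ring C. It is the better plan on one point, the inherently six-membered outcome, and the weaker one on the origin of ring A.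

Alternative 2: The cut is the O1–C8a bond. The diketone A5 is one Claisen condensation away from two commercial arenes.
- Forward key step: (NH4)2Ce(NO3)6 would oxidise the para-dimethoxy pair of A5 to an acylquinone, whose enol oxygen adds to C8a; reoxidation would give the flavone-5,8-quinone A4. Reduction to the hydroquinone A6 (for example with Na2S2O4) and double O-methylation would complete 19.
- In its favour: it is very short, and it differentiates the C8a oxygen by connectivity just as the chosen plan does. It needs no tin, no palladium and no protecting group.
- Against it here: tetravalent cerium is not selective a priori. Ring B and the enolised diketone carbon are oxidisable, and the adjacent 4,5-dimethoxy pair can lead to an ortho-quinone. A4 is electrophilic at C6 and at the C7 vinylogous ester. A6 is air-sensitive, and its C5 hydroxyl is chelated to the C4 carbonyl and should methylate slowly. The oxidation level is raised and then lowered again.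
- Comparison: structurally both plans fix the C8a oxygen by connectivity, but this one buys ring A as an arene and the chosen one builds it. Mechanistically it rests on a chemoselective single-electron oxidation in a molecule with three oxidisable sites, against a coupling and pericyclic sequence with no chemoselectivity issue of that kind. On step economy (about four steps against nine) it is clearly the better plan. The chosen plan is preferred only because it avoids the oxidation–reduction detour and the chemoselectivity risk.

Alternative 3: The cut is the C5–C6 bond of ring A. The precursor A8 is a 4-pyranone (the future ring C, already bearing ring B) with an ester at the future C4a and a 1-methoxy-2-oxopropyl chain at the future C8a.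
- Forward key step: base would form the methyl ketone enolate, whose carbon (C6) attacks the ester carbonyl (C5) in a Dieckmann-type closure. The cyclic diketone would enolise to the 5,7-dihydroxy arene A7, and double O-methylation of A7 would give 19.
- In its favour: like the chosen plan it builds ring A de novo with the oxygen pattern fixed by the chain. The closure is a single ionic step at low temperature without tin or palladium. Both hydroxyls of A7 are to be methylated, so the last step has no selectivity demand.
- Against it here: A8 is densely functionalised and needs a long preparation. Its most acidic position is the CH(OMe) carbon and not the methyl group, so the productive enolate is the minor one. Alkoxide bases can open the pyranone at C2 or C6. The chelated C5 hydroxyl of A7 should methylate slowly.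
- Comparison: on structure it is the equal of the chosen plan, since both solve ring A by construction. On mechanism it is simpler. On step economy it is expected to be worse, because the effort moves into A8, whereas 3 and 7 are each one or two steps from commercial materials.

Key step: step 4

Remark: 2, 3, 8 and 10 are racemic, which is immaterial because 19 has no stereocentre. Atom-by-atom mapping of the ring expansion, and the descriptor of 7 (tin outranks oxygen, hence Z for tin cis to the ester), showed the structures to be mutually consistent, so none was altered and 3 and 7 are used without protecting groups.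

## Route

Step 1
Reactants: 1 dimethyl squarate (3,4-dimethoxycyclobut-3-ene-1,2-dione)
Product: 2 4-hydroxy-2,3-dimethoxycyclobut-2-en-1-one (racemic)
Conditions: LiAlH(O-t-Bu)3 (1.05 equiv), THF, −78 °C; aq. KNaC4H4O6, 0 °C
Reagents that add atoms: none
Why: 1,2-Reduction of one of the two equivalent vinylogous ester carbonyls by a bulky, mild hydride, which should stop at the mono-alcohol at −78 °C; the neutral tartrate work-up protects the acid-labile product, and the new stereocentre is formed racemic and is destroyed later.

Step 2
Reactants: 2 4-hydroxy-2,3-dimethoxycyclobut-2-en-1-one (racemic)
Product: 3 4-chloro-2,3-dimethoxycyclobut-2-en-1-one (racemic)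
Conditions: PPh3, N-chlorosuccinimide, CH2Cl2, −20 °C (premixed); then 2, −20 → 0 °C; used without storage
Reagents that add atoms: N-chlorosuccinimide, O=C1CCC(=O)N1Cl
Why: Appel-type deoxychlorination under neutral conditions: the alkoxyphosphonium ion at C4, which is α to the ketone, should be displaced directly by chloride (SN2), while the absence of protic acid and of free phosphine suppresses ionisation with allylic transposition and attack on the α-chloroketone; the stereocentre is racemic.

Step 3
Reactants: 4 methyl (E)-3-methoxyacrylate; 5 tributyltin chloride
Product: 7 methyl (Z)-3-methoxy-3-(tributylstannyl)acrylate, via vinyllithium 6 (not isolated)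
Conditions: LiN(i-Pr)2 (commercial solution), THF, −90 °C; then Bu3SnCl, −90 → −40 °C
Reagents that add atoms: none
Why: Directed β-lithiation of a β-alkoxyacrylate: the C3 hydrogen cis to the ester is removed because the ester carbonyl chelates lithium and the methoxy oxygen acidifies the vinylic C–H; the configurationally stable vinyllithium 6 should be stannylated with retention, and the descriptor changes from E to Z only because tin outranks oxygen.

Step 4
Reactants: 3 4-chloro-2,3-dimethoxycyclobut-2-en-1-one (racemic); 7 methyl (Z)-3-methoxy-3-(tributylstannyl)acrylate
Product: 11 methyl 2-hydroxy-3,4,6-trimethoxybenzoate, via alkenylcyclobutenone 8 (not isolated), via dienylketene 9 (not isolated), via cyclohexadienone 10 (not isolated)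
Conditions: PdCl2(PhCN)2 (5 mol %), P(2-furyl)3 (10 mol %), dioxane, 50 °C; then 100 °C; aq. KF work-up
Reagents that add atoms: none
Why: Zerovalent palladium, formed in situ from PdCl2(PhCN)2 and kept labile by the weakly donating P(2-furyl)3, should insert into the activated C4–Cl bond of 3, and Stille transmetalation of the α-methoxyalkenyl group of 7 followed by reductive elimination forms the C5–C6 bond with retention of alkene geometry to give 8. At 100 °C the strained ring of 8 should open by a conrotatory 4-electron electrocyclic reaction to the dienylketene 9; the opening is reversible, so the rotamer with the alkenyl group turned inward is drained productively. The ketene carbon (future C8a) then bonds to the acrylate CH carbon (future C4a) in a disrotatory 6-electron electrocyclisation that closes ring A as the six-membered dienone 10, and enolisation, driven by aromatisation and by the hydrogen bond to the ester, gives 11. The closest known reaction type is the palladium-catalysed cross-coupling of 4-chlorocyclobutenones with alkenylstannanes with thermal ring expansion to phenols; only this oxygenation pattern is new. No stereocentre remains, since the racemic centres of 3, 8 and 10 are erased on aromatisation. The selectivity needed is regiochemical and is built into the connectivity: the tin-bearing carbon can only join the carbon that carried chlorine and the ketene carbon can only reach the other alkene carbon, so the cyclobutenone carbonyl must end as the single free hydroxyl between the C8 methoxy group and the ester. Coupling with allylic transposition at C2 would need attack at a fully substituted carbon with loss of enone conjugation and is not expected. The geometry of the acrylate double bond is lost in the closure, so any E/Z isomerisation of 8 is harmless.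

Step 5
Reactants: 11 methyl 2-hydroxy-3,4,6-trimethoxybenzoate
Product: 12 2-hydroxy-3,4,6-trimethoxybenzoic acid
Conditions: KOH, MeOH/H2O, 70 °C, Ar; then aq. HCl, 0 °C, to pH 2
Reagents that add atoms: water, O
Why: Saponification by acyl–oxygen cleavage; heating should overcome the di-ortho substitution and the deactivation by the phenoxide, argon protects the electron-rich phenoxide from air, and cold acidification without heating avoids protodecarboxylation of the salicylic acid.

Step 6
Reactants: 12 2-hydroxy-3,4,6-trimethoxybenzoic acid
Product: 13 2-acetoxy-3,4,6-trimethoxybenzoic acid
Conditions: Ac2O, pyridine, DMAP (cat.), 0 °C → rt; then H2O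
Reagents that add atoms: acetic anhydride, CC(=O)OC(C)=O
Why: Nucleophile-catalysed O-acetylation of the phenol; any mixed carboxylic anhydride formed at the acid should be hydrolysed at its unhindered acetyl carbonyl in the aqueous quench, leaving the aryl acetate that masks the C8a oxygen for acid chloride formation.

Step 7
Reactants: 14 2,3,4-trimethoxybenzaldehyde
Product: 15 1-ethynyl-2,3,4-trimethoxybenzene
Conditions: dimethyl (1-diazo-2-oxopropyl)phosphonate, K2CO3, MeOH, rt
Reagents that add atoms: dimethyl (1-diazo-2-oxopropyl)phosphonate, CC(=O)C(=[N+]=[N-])P(=O)(OC)OC
Why: Ohira–Bestmann variant of the Seyferth–Gilbert homologation: methanolysis of the acetyl group releases the diazomethylphosphonate anion, which olefinates the non-enolisable aldehyde; loss of N2 and a 1,2-shift should then give the terminal alkyne under mild base that leaves the aryl ethers untouched.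

Step 8
Reactants: 13 2-acetoxy-3,4,6-trimethoxybenzoic acid; 15 1-ethynyl-2,3,4-trimethoxybenzene
Product: 17 2,3,5-trimethoxy-6-[3-(2,3,4-trimethoxyphenyl)prop-2-ynoyl]phenyl acetate, via acid chloride 16 (not isolated)
Conditions: (COCl)2, DMF (cat.), CH2Cl2, 0 °C → rt, evaporate; then 15, PdCl2(PPh3)2 (2 mol %), CuI (4 mol %), Et3N, THF, rt
Reagents that add atoms: oxalyl chloride, O=C(Cl)C(=O)Cl (its chlorine is present in 16 only and is lost again in the coupling)
Why: Vilsmeier-catalysed acid chloride formation followed by acyl Sonogashira coupling: zerovalent palladium inserts into the acyl C–Cl bond, the alkynylcopper formed from 15, CuI and Et3N transmetalates, and reductive elimination forms the C3–C4 bond; at room temperature neither CO loss from the aroyl–palladium species nor cleavage of the aryl acetate is expected.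

Step 9
Reactants: 17 2,3,5-trimethoxy-6-[3-(2,3,4-trimethoxyphenyl)prop-2-ynoyl]phenyl acetate
Product: 19 5,7,8-trimethoxy-2-(2,3,4-trimethoxyphenyl)-4H-chromen-4-one (2',3',4',5,7,8-hexamethoxyflavone), via enaminone 18 (not isolated)
Conditions: Et2NH (excess), EtOH, rt; then AcOH, 80 °C
Reagents that add atoms: diethylamine, CCNCC (its nitrogen is present in 18 only and is lost again in the ring closure)
Why: Diethylamine should add in conjugate fashion to the ynone and cleave the aryl acetate by aminolysis, in either order, to give the o-hydroxyaryl enaminone 18; on mild acid activation the phenol oxygen can attack only the amine-bearing carbon C2 (6-endo addition–elimination with loss of Et2NH), which forms O1–C2 and excludes the 5-exo closure open to a free hydroxy ynone.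

## Compound list

1 | dimethyl squarate (3,4-dimethoxycyclobut-3-ene-1,2-dione) | COC1=C(OC)C(=O)C1=O | starting material
2 | 4-hydroxy-2,3-dimethoxycyclobut-2-en-1-one (racemic) | O=C1C(OC)=C(OC)C1O | intermediate
3 | 4-chloro-2,3-dimethoxycyclobut-2-en-1-one (racemic) | O=C1C(OC)=C(OC)C1Cl | intermediate
4 | methyl (E)-3-methoxyacrylate | CO/C=C/C(=O)OC | starting material
5 | tributyltin chloride | CCCC[Sn](Cl)(CCCC)CCCC | starting material
6 | methyl (E)-3-lithio-3-methoxyacrylate (lithium cis to the ester) | [Li]/C(OC)=C\C(=O)OC | intermediate
7 | methyl (Z)-3-methoxy-3-(tributylstannyl)acrylate | CCCC[Sn](CCCC)(CCCC)/C(OC)=C\C(=O)OC | intermediate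
8 | methyl (E)-3-(2,3-dimethoxy-4-oxocyclobut-2-en-1-yl)-3-methoxyacrylate (racemic) | COC(=O)/C=C(/OC)C1C(=O)C(OC)=C1OC | intermediate
9 | methyl (2E,4E)-3,5,6-trimethoxy-7-oxohepta-2,4,6-trienoate (dienylketene) | COC(=O)/C=C(/OC)\C=C(\OC)/C(OC)=C=O | intermediate
10 | methyl 2,4,5-trimethoxy-6-oxocyclohexa-2,4-diene-1-carboxylate (racemic) | COC(=O)C1C(=O)C(OC)=C(OC)C=C1OC | intermediate
11 | methyl 2-hydroxy-3,4,6-trimethoxybenzoate | COC(=O)c1c(O)c(OC)c(OC)cc1OC | intermediate
12 | 2-hydroxy-3,4,6-trimethoxybenzoic acid | OC(=O)c1c(O)c(OC)c(OC)cc1OC | intermediate
13 | 2-acetoxy-3,4,6-trimethoxybenzoic acid | CC(=O)Oc1c(OC)c(OC)cc(OC)c1C(O)=O | intermediate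
14 | 2,3,4-trimethoxybenzaldehyde | COc1ccc(C=O)c(OC)c1OC | starting material
15 | 1-ethynyl-2,3,4-trimethoxybenzene | COc1ccc(C#C)c(OC)c1OC | intermediate
16 | 2-acetoxy-3,4,6-trimethoxybenzoyl chloride | CC(=O)Oc1c(OC)c(OC)cc(OC)c1C(Cl)=O | intermediate
17 | 2,3,5-trimethoxy-6-[3-(2,3,4-trimethoxyphenyl)prop-2-ynoyl]phenyl acetate | CC(=O)Oc1c(OC)c(OC)cc(OC)c1C(=O)C#Cc1ccc(OC)c(OC)c1OC | intermediate
18 | (E)-3-(diethylamino)-1-(2-hydroxy-3,4,6-trimethoxyphenyl)-3-(2,3,4-trimethoxyphenyl)prop-2-en-1-one | CCN(CC)/C(=C/C(=O)c1c(O)c(OC)c(OC)cc1OC)c1ccc(OC)c(OC)c1OC | intermediate
19 | 5,7,8-trimethoxy-2-(2,3,4-trimethoxyphenyl)-4H-chromen-4-one (2',3',4',5,7,8-hexamethoxyflavone) | COc1ccc(-c2cc(=O)c3c(OC)cc(OC)c(OC)c3o2)c(OC)c1OC | target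

## Step count and least certain steps

Total step count: 9. Longest linear sequence: 7 steps (1, 2, 4, 5, 6, 8, 9) from 1; steps 3 and 7 are convergent branches.

Step 4 (key step).
- Most likely failure: transmetalation from the hindered, α-oxygenated and ester-conjugated stannane is slow compared with decay of the labile chloride and its palladium adduct. That would show as protodestannylation by traces of HCl, reductive dimerisation of the four-membered ring fragment, or loss of a methyl group with allylic transposition. Interception of the ketene by adventitious nucleophiles before ring closure is a second risk.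
- Fallback: it sets out from 6 and 3 and comes back at 8. The vinyllithium 6, generated as in step 3, would be transmetalated at −90 °C with ZnCl2 to methyl (Z)-3-(chlorozincio)-3-methoxyacrylate F1. F1 would be coupled with 3 under Pd(PPh3)4 in THF at 0 °C to room temperature (Negishi coupling) to give 8. 8 would then be heated separately in dioxane at 100 °C, passing through 9 and 10 to 11. Zinc transmetalates far faster than tin, the coupling is uncoupled from the thermolysis, and 7 need not be isolated or purified.

Step 2.
- Most likely failure: ionisation at C4 instead of direct displacement, because the cation is stabilised by the C2 methoxy group; chloride would then enter with allylic transposition and a methyl group would be lost, giving a cyclobutenedione. Decomposition of the chloride on silica or on standing is a second risk.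
- Fallback: it sets out from 2 and comes back at 8. 2 would be acylated under basic, non-ionising conditions (ClCO2Me, pyridine, CH2Cl2, 0 °C) to 2,3-dimethoxy-4-oxocyclobut-2-en-1-yl methyl carbonate F2. Allylic carbonates undergo oxidative addition to zerovalent palladium under neutral conditions, and the methoxide released on loss of CO2 activates the stannane. F2 and 7 under the catalyst of step 4 at 50 °C should therefore give 8, which continues to 11 at 100 °C. No carbon–halogen bond is needed.

Step 5.
- Most likely failure: incomplete saponification, because hydroxide must attack an ester flanked by two ortho substituents and deactivated by the neighbouring phenoxide. The other risk is protodecarboxylation of the very electron-rich salicylic acid during acidification or later handling.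
- Fallback: it sets out from 11 and comes back at 19, and it never forms the free acid. 11 would be protected (chloromethyl methyl ether, i-Pr2NEt, CH2Cl2) as methyl 3,4,6-trimethoxy-2-(methoxymethoxy)benzoate F3. F3 would be condensed with commercial 2',3',4'-trimethoxyacetophenone in a crossed Claisen condensation (NaH, THF, 65 °C) to 1-[3,4,6-trimethoxy-2-(methoxymethoxy)phenyl]-3-(2,3,4-trimethoxyphenyl)propane-1,3-dione F4. HCl in MeOH at 60 °C should remove the acetal to give 1-(2-hydroxy-3,4,6-trimethoxyphenyl)-3-(2,3,4-trimethoxyphenyl)propane-1,3-dione F5 and cyclodehydrate it to 19. The protected ester no longer carries a phenoxide, and ring C is closed from a 1,3-diketone, which cannot give a five-membered ring. Hindrance at the ester remains the weak point of this variant.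

Step 8.
- Most likely failure: oxidative addition and transmetalation are slow at the di-ortho-substituted aroyl chloride. Oxidative dimerisation of the alkyne on copper, loss of CO from the aroyl–palladium species, or acetyl transfer could then compete.
- Fallback: it sets out from 12 and 15 and comes back at 18. 12 would be converted with 1,1'-carbonyldiimidazole and N,O-dimethylhydroxylamine hydrochloride into the Weinreb amide 2-hydroxy-N,3,4,6-tetramethoxy-N-methylbenzamide F6. 15 would be deprotonated with n-BuLi in THF at −78 °C to lithium (2,3,4-trimethoxyphenyl)acetylide F7. An excess of F7 (one equivalent is consumed by the phenol) would add to F6, and the chelated tetrahedral intermediate should collapse on work-up to 1-(2-hydroxy-3,4,6-trimethoxyphenyl)-3-(2,3,4-trimethoxyphenyl)prop-2-yn-1-one F8. F8 under the conditions of step 9 would give 18 and then 19. This avoids the acetate, the acid chloride and both metals.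

## Further compounds

F1 | step 4 | methyl (Z)-3-(chlorozincio)-3-methoxyacrylate | Cl[Zn]/C(OC)=C\C(=O)OC
F2 | step 2 | 2,3-dimethoxy-4-oxocyclobut-2-en-1-yl methyl carbonate (racemic) | COC(=O)OC1C(=O)C(OC)=C1OC
F3 | step 5 | methyl 3,4,6-trimethoxy-2-(methoxymethoxy)benzoate | COCOc1c(OC)c(OC)cc(OC)c1C(=O)OC
F4 | step 5 | 1-[3,4,6-trimethoxy-2-(methoxymethoxy)phenyl]-3-(2,3,4-trimethoxyphenyl)propane-1,3-dione | COCOc1c(OC)c(OC)cc(OC)c1C(=O)CC(=O)c1ccc(OC)c(OC)c1OC
F5 | step 5 | 1-(2-hydroxy-3,4,6-trimethoxyphenyl)-3-(2,3,4-trimethoxyphenyl)propane-1,3-dione | COc1cc(OC)c(OC)c(O)c1C(=O)CC(=O)c1ccc(OC)c(OC)c1OC
F6 | step 8 | 2-hydroxy-N,3,4,6-tetramethoxy-N-methylbenzamide | CON(C)C(=O)c1c(O)c(OC)c(OC)cc1OC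
F7 | step 8 | lithium (2,3,4-trimethoxyphenyl)acetylide | [Li]C#Cc1ccc(OC)c(OC)c1OC
F8 | step 8 | 1-(2-hydroxy-3,4,6-trimethoxyphenyl)-3-(2,3,4-trimethoxyphenyl)prop-2-yn-1-one | COc1ccc(C#CC(=O)c2c(O)c(OC)c(OC)cc2OC)c(OC)c1OC
A1 | alternative 1 | 3-chloro-5,7,8-trimethoxy-2-(2,3,4-trimethoxyphenyl)-4H-chromen-4-one | COc1ccc(-c2oc3c(OC)c(OC)cc(OC)c3c(=O)c2Cl)c(OC)c1OC
A2 | alternative 1 | tert-butyl(dimethyl){[4,6,7-trimethoxy-2-(2,3,4-trimethoxyphenyl)-1-benzofuran-3-yl]oxy}silane | COc1ccc(-c2oc3c(OC)c(OC)cc(OC)c3c2O[Si](C)(C)C(C)(C)C)c(OC)c1OC
A3 | alternative 1 | 4,6,7-trimethoxy-2-(2,3,4-trimethoxyphenyl)-1-benzofuran-3(2H)-one (racemic) | COc1ccc(C2Oc3c(OC)c(OC)cc(OC)c3C2=O)c(OC)c1OC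
A4 | alternative 2 | 7-methoxy-2-(2,3,4-trimethoxyphenyl)-4H-chromene-4,5,8-trione | COc1ccc(-c2cc(=O)c3c(o2)C(=O)C(OC)=CC3=O)c(OC)c1OC
A5 | alternative 2 | 1-(2,4,5-trimethoxyphenyl)-3-(2,3,4-trimethoxyphenyl)propane-1,3-dione | COc1ccc(C(=O)CC(=O)c2cc(OC)c(OC)cc2OC)c(OC)c1OC
A6 | alternative 2 | 5,8-dihydroxy-7-methoxy-2-(2,3,4-trimethoxyphenyl)-4H-chromen-4-one | COc1ccc(-c2cc(=O)c3c(O)cc(OC)c(O)c3o2)c(OC)c1OC
A7 | alternative 3 | 5,7-dihydroxy-8-methoxy-2-(2,3,4-trimethoxyphenyl)-4H-chromen-4-one | COc1ccc(-c2cc(=O)c3c(O)cc(O)c(OC)c3o2)c(OC)c1OC
A8 | alternative 3 | methyl 2-(1-methoxy-2-oxopropyl)-4-oxo-6-(2,3,4-trimethoxyphenyl)-4H-pyran-3-carboxylate (racemic) | COC(=O)c1c(C(OC)C(C)=O)oc(-c2ccc(OC)c(OC)c2OC)cc1=O
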